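The readings come from a simulation with made-up constants; noise was put on by code.

6 questions on 3 flasks ask which pool leads at the end and how large it is.

| setting | south | west | elm | maple | ash |
|---|---|---|---|---|---|
| substrate | 0.017 M | 0.017 M | 0.017 M | 0.017 M | 0.017 M |
| reagent | 0.0094 M | 0.014 M | 0.0187 M | 0.0187 M | 0.0187 M |
| free catalyst | 0.85 mM | 0.85 mM | 0.85 mM | 0.85 mM | 0.85 mM |
| temperature | 9 °C | 18 °C | 21 °C | 5 °C | 13 °C |
| remark | run made earlier | run made earlier |  |  |  |
| time |  |  | 10 h | 10 h | 10 h |

| run | time / h | product / % | catalyst intermediate C / % | catalyst intermediate A / % | substrate / % |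
|---|---|---|---|---|---|
| south | 0.833 | 0.8 | 0.6 | 2.4 | 95.4 |
| south | 1.50 | 3.4 | 1.6 | 2.3 | 93.7 |
| south | 2.50 | 5.9 | 1.1 | 3.9 | 90.2 |
| south | 3.00 | 6.6 | 0.1 | 2.6 | 88.8 |
| south | 4.00 | 9.3 | 0.2 | 2.2 | 87.6 |
| south | 5.00 | 10.7 | 1.1 | 3.0 | 85.1 |
| south | 6.00 | 13.3 | 0.9 | 2.7 | 83.6 |
| west | 0.167 | 0.1 | 1.1 | 2.6 | 95.6 |
| west | 0.500 | 2.3 | 1.9 | 2.3 | 94.6 |
| west | 0.833 | 5.1 | 1.2 | 3.1 | 90.8 |
| west | 1.33 | 8.1 | 0 | 2.5 | 88.3 |
| west | 2.00 | 12.8 | 0.7 | 3.4 | 83.1 |
| west | 2.50 | 15.7 | 0.7 | 2.9 | 81.5 |
| west | 3.00 | 18.4 | 1.3 | 3.6 | 78.4 |

(standard deviation of a reading: 0.5 percentage points)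

- which of these there is most of at the end, counted by the substrate in it, elm (catalyst intermediate C / catalyst intermediate A / product / substrate)
- which of these there is most of at the end, counted by the substrate in it, maple (catalyst intermediate C / catalyst intermediate A / product / substrate)
- which of these there is most of at the end, counted by the substrate in it, ash (catalyst intermediate C / catalyst intermediate A / product / substrate)
- the largest of these amounts at the end, in percent of the substrate charged, elm
- the largest of these amounts at the end, in percent of the substrate charged, maple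
- the largest of these amounts at the end, in percent of the substrate charged, ash

- what is said of product includes crystals
- what is said of by-product includes idle complex
- crystals is a solid; its amount is given per volume of the solution
- the numbers in the tables scatter with a standard deviation of 0.5 percentage points
- steps under discussion: substrate + free catalyst -> catalyst intermediate A; reagent + catalyst intermediate A <-> catalyst intermediate B; catalyst intermediate B <-> by-product + catalyst intermediate C; catalyst intermediate C -> free catalyst + product; crystals <-> product; free catalyst + by-product <-> idle complex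

1. One number can stand in for each product curve. This is the mean constant κ (a pseudo-first-order constant): minus the natural log of the share of substrate not yet product, divided by time. The last south reading gives 0.0238 h⁻¹ and the last west reading 0.0678 h⁻¹. The west reading at 2.00 h gives 0.0685 h⁻¹, so κ reads about the same at both west times.

2. From south to west, κ grows by a factor of 2.85, but temperature and reagent rise together. In my own reckoning, that factor acts per equal temperature step, with nothing added for the extra reagent. Elm's mean constant is then 0.0961 h⁻¹, ash's 0.0379 h⁻¹ and maple's 0.0149 h⁻¹.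

3. Now draw the curve. Product lags at first: at 0.167 h the west run shows 0.1 % product but already 2.6 % catalyst intermediate A. The catalyst can hold 5.00 % of the substrate charge. After the lag, product climbs each hour by about κ of what is not yet product.

4. Product passes half the charge when the share not yet product reaches 0.5. By κ that is 7.21 h in elm, earlier than the end. It is 18.3 h in ash and 46.4 h in maple, both later than the end. In these 3 flasks the curve bends towards the whole charge, since c(reagent) is 1.10 times c(substrate).

5. At the end, elm should hold 61.7 % product. Taking off the 3.6 % that the last west reading shows on catalyst intermediate A, ash should hold 64.9 % substrate and maple 82.5 %.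

6. The forecast says product at 60 % for elm, substrate at 76 % for maple and substrate at 58 % for ash, noting that “Temperature and reagent are confounded between the runs”.

7. The flasks give product at 53.5 % in elm, substrate at 78.2 % in maple and substrate at 64.2 % in ash.

    substrate + free catalyst → catalyst intermediate A (k = 120 M⁻¹ h⁻¹, Ea = 59.0 kJ mol⁻¹)
    reagent + catalyst intermediate A ⇌ catalyst intermediate B (K = 6.10 M⁻¹, k = 120 M⁻¹ h⁻¹, Ea = 53.0 kJ mol⁻¹, ΔH = −10.0 kJ mol⁻¹)
    catalyst intermediate B ⇌ by-product + catalyst intermediate C (K = 0.0280 M, k = 40.0 h⁻¹, Ea = 80.0 kJ mol⁻¹, ΔH = 9.00 kJ mol⁻¹)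
    catalyst intermediate C → free catalyst + product (k = 1.70 h⁻¹, Ea = 79.0 kJ mol⁻¹)
    crystals ⇌ product, rate k5*(cs5 - [product]) while solid is left; crystals form when [product] > cs5 (solubility = 0.420 mM, k = 14.0 h⁻¹)
    free catalyst + by-product ⇌ idle complex (K = 1400 M⁻¹, k = 73.0 M⁻¹ h⁻¹, Ea = 44.0 kJ mol⁻¹, ΔH = −71.0 kJ mol⁻¹)
    (constants at 5 °C)

8. Elm's result means a mean constant of 0.0766 h⁻¹, lower than the 0.0961 h⁻¹ carried forward. Elm and maple share their charge, and the difference in temperature is the main reason for the gap in product between them: elm gives 53.5 %, and at maple's temperature the same charge gives 18.8 %. In mean constants the flasks put that step at a factor of 3.69, smaller than the 6.45 of my reckoning, which put the south-to-west growth on temperature.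

9. Now read elm at 4.0 h, which is earlier than the reckoned half-way time of 7.21 h. So substrate should lead, and 0.0961 h⁻¹ gives 31.9 % product. That flask gives substrate in the lead at 65.8 %, with product at 31.3 %.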